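The ring atoms are labelled O1, C2 (bearing the CBr2Et arm), C3, C4 (C=O), C5 and C6. The 4‑pyranone is cut at C3–C4 and O1–C6. The O1–C6(Br)=C5(Br)–C4(=O) arc is a vinylogous acyl bromide and is supplied by 2,3,3‑tribromoacryloyl chloride. C3, C2 and the side chain come from 3,3‑dibromopentan‑2‑one, a ketone that can enolise only at its methyl group. In a single operation, C‑acylation followed by closure through the enol oxygen with loss of bromide should deliver the whole carbon skeleton, the ring and four of the five bromines. Bromination of the one remaining ring C–H (C3) then finishes the synthesis.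

Key step: step 6

Remark: the target has no stereogenic centre or axis (the side‑chain carbon carries two bromines and the ring is planar), so it is achiral and no step has to set or preserve configuration.

Step 1
Reactants: 1 propiolic acid; 2 bromine
Product: 4 3‑bromopropiolic acid, via potassium 3‑bromopropiolate 3 (not isolated)
Conditions: Br2, aq. KOH (KOBr formed in situ), 0 °C; then cold dil. H2SO4, Et2O extraction; solution kept cold and used at once
Reagents that add atoms: bromine (2), BrBr
Why: Hypobromite halogenation of the acidic acetylenic C–H of the propiolate salt (electrophilic bromination of a terminal alkyne under basic conditions) should give the bromoalkynoate, which is held at 0 °C to suppress decarboxylation and is released as the acid on acidification.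

Step 2
Reactants: 4 3‑bromopropiolic acid; 2 bromine
Product: 5 2,3,3‑tribromoacrylic acid
Conditions: Br2 (1.05 equiv), CHCl3, 0 °C → rt
Reagents that add atoms: bromine (2), BrBr
Why: Halogen addition across the C≡C bond of the 1‑bromoalkyne should stop at the tribromoalkene, which is too electron‑poor to take up a second equivalent, and no E/Z question arises because C3 carries two bromines.

Step 3
Reactants: 5 2,3,3‑tribromoacrylic acid
Product: 6 2,3,3‑tribromoacryloyl chloride
Conditions: (COCl)2, cat. DMF, CH2Cl2, 0 °C → rt; volatiles removed, used crude
Reagents that add atoms: oxalyl chloride, O=C(Cl)C(=O)Cl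
Why: Acid chloride formation under Vilsmeier‑type catalysis should be clean because the acid has no α‑hydrogen (no ketene pathway) and the vinylic bromines are inert to the neutral, anhydrous conditions.

Step 4
Reactants: 7 3‑ethylpentane‑2,4‑dione
Product: 8 3‑diazopentan‑2‑one
Conditions: p‑ABSA (1.1 equiv), DBU (1.2 equiv), MeCN, 0 °C → rt; extracted into CH2Cl2, washed with dil. NaOH, solution used directly (not concentrated to dryness, not distilled)
Reagents that add atoms: 4‑acetamidobenzenesulfonyl azide (p‑ABSA), CC(=O)Nc1ccc(cc1)S(=O)(=O)N=[N+]=[N-]
Why: Regitz‑type deacylative diazo transfer should apply because the central carbon of 7 has only one hydrogen, so after attack of the enolate on the azide one acetyl group is passed to the sulfonamide nitrogen and the diazo group is left exactly on the carbon that is to become CBr2.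

Step 5
Reactants: 8 3‑diazopentan‑2‑one; 2 bromine
Product: 9 3,3‑dibromopentan‑2‑one
Conditions: Br2 (1.0 equiv, dropwise), CH2Cl2, −30 → 0 °C; aq. Na2S2O3/NaHCO3 wash
Reagents that add atoms: bromine (2), BrBr
Why: Geminal dihalogenation of an α‑diazo ketone (electrophilic bromination at the diazo carbon, then displacement of N2 by bromide) should place both bromines on C3 only, and since no HBr is formed no acid‑catalysed bromination of the methyl side is expected.

Step 6
Reactants: 9 3,3‑dibromopentan‑2‑one; 6 2,3,3‑tribromoacryloyl chloride
Product: 12 2,3‑dibromo‑6‑(1,1‑dibromopropyl)‑4H‑pyran‑4‑one, via bromomagnesium enolate 10 (not isolated), via 1,1,2,6,6‑pentabromooct‑1‑ene‑3,5‑dione 11 (not isolated)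
Conditions: MgBr2·OEt2 (2.5 equiv), i‑Pr2NEt (3.5 equiv), CH2Cl2, 0 °C → rt; 1 M HCl work‑up
Reagents that add atoms: none
Why: MgBr2 and the hindered amine should enolise 9 at its only acidic position, the methyl group, to give the chelating magnesium enolate 10, whose carbon attacks the acyl chloride carbon of 6 to form the C3–C4 bond and the 1,3‑diketone 11 (soft‑enolisation Claisen‑type C‑acylation of a ketone by an acid chloride). The enol oxygen on C2 of 11 then adds to the CBr2 terminus of the tribromovinyl ketone and bromide is expelled, forming O1–C6 in a 6‑endo‑trig oxa‑Michael addition–elimination that leaves the conjugated 4‑pyranone, with the excess amine taking up the HBr. The closest known chemistry is the annulation of ketone enolates with β,β‑dihalo‑ or β,β‑bis(alkylthio)acryloyl chlorides to 2‑hetero‑substituted 4‑pyranones. No stereocentre is formed. The step needs C‑ over O‑acylation and attack at the acyl carbon in preference to the CBr2 terminus, both favoured by the magnesium‑bound enolate and the much higher electrophilicity of the acyl chloride; the regiochemistry is fixed by the substrates, since the CBr2 side of 9 has no α‑hydrogen and 6 has no α‑hydrogen from which a ketene could arise. The weak base and low starting temperature should hold back bromine transfer from the CBr2 centre and Favorskii‑type ionisation of 10.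

Step 7
Reactants: 12 2,3‑dibromo‑6‑(1,1‑dibromopropyl)‑4H‑pyran‑4‑one; 2 bromine
Product: 13 2,3,5‑tribromo‑6‑(1,1‑dibromopropyl)‑4H‑pyran‑4‑one
Conditions: Br2 (3 equiv), AcOH, 60 °C, dark
Reagents that add atoms: bromine (2), BrBr
Why: Electrophilic halogenation of a 4‑pyranone should occur at C3, the β‑carbon of the O1–C2=C3 enol ether and the only ring carbon that still bears hydrogen, through an O1‑stabilised cationic adduct that loses a proton, while the non‑nucleophilic acidic medium spares the displaceable C6–Br bond.

Compound list
1 | propiolic acid (prop‑2‑ynoic acid) | C#CC(=O)O | starting material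
2 | bromine | BrBr | starting material
3 | potassium 3‑bromopropiolate | [K+].[O-]C(=O)C#CBr | intermediate
4 | 3‑bromopropiolic acid (3‑bromoprop‑2‑ynoic acid) | OC(=O)C#CBr | intermediate
5 | 2,3,3‑tribromoacrylic acid (2,3,3‑tribromoprop‑2‑enoic acid) | OC(=O)C(Br)=C(Br)Br | intermediate
6 | 2,3,3‑tribromoacryloyl chloride | O=C(Cl)C(Br)=C(Br)Br | intermediate
7 | 3‑ethylpentane‑2,4‑dione | CCC(C(C)=O)C(C)=O | starting material
8 | 3‑diazopentan‑2‑one | CCC(=[N+]=[N-])C(C)=O | intermediate
9 | 3,3‑dibromopentan‑2‑one | CCC(Br)(Br)C(C)=O | intermediate
10 | bromomagnesium 3,3‑dibromopent‑1‑en‑2‑olate (magnesium enolate of 9) | CCC(Br)(Br)C(=C)O[Mg]Br | intermediate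
11 | 1,1,2,6,6‑pentabromooct‑1‑ene‑3,5‑dione | CCC(Br)(Br)C(=O)CC(=O)C(Br)=C(Br)Br | intermediate
12 | 2,3‑dibromo‑6‑(1,1‑dibromopropyl)‑4H‑pyran‑4‑one | CCC(Br)(Br)c1cc(=O)c(Br)c(Br)o1 | intermediate
13 | 2,3,5‑tribromo‑6‑(1,1‑dibromopropyl)‑4H‑pyran‑4‑one | CCC(Br)(Br)c1oc(Br)c(Br)c(=O)c1Br | target

Total step count: 7. Longest linear sequence: 5 steps (steps 1, 2, 3, 6, 7); the ketone branch (steps 4, 5) joins at step 6.

Steps most likely to fail

Step 6. The risks are competing O‑acylation, transfer of bromine from the CBr2 centre to the enolate carbon or Favorskii‑type ionisation of the enolate in the bromide‑rich basic medium, and stalling of the ring closure at the magnesium chelate of the diketone. The fallback sets out from 9 and comes back at 12. It avoids a free enolate altogether: 9 would be O‑silylated (TMSOTf, Et3N, CH2Cl2, 0 °C) to [(3,3‑dibromopent‑1‑en‑2‑yl)oxy]trimethylsilane F1. This neutral enol ether would be C‑acylated by 6 with ZnCl2 in CH2Cl2/Et2O (Lewis‑acid acylation of a silyl enol ether, a known route to 1,3‑diketones) to give 11, which would be closed with i‑Pr2NEt in CH2Cl2 to 12.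

Step 7. The risks are sluggish electrophilic attack on an electron‑poor ring position that is shielded by the CBr2Et group, and solvolytic displacement of the C6 bromide if the conditions have to be forced. The fallback sets out from 11 and comes back at 13, inverting the order of bromination and ring closure. The acylation of step 6 would be held at the stage of 11 (magnesium chelate, 0 °C) and NBS added, which should brominate the doubly activated C4 methylene as 1,3‑diketones do readily. This gives 1,1,2,4,6,6‑hexabromooct‑1‑ene‑3,5‑dione F2 (racemic at C4, largely enolised). Closure with i‑Pr2NEt by the same addition–elimination would then give 13 directly.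

Step 1. The risks are decarboxylation of the bromoalkynoate to volatile, hazardous bromoacetylene and loss of the water‑soluble, lachrymatory acid during isolation. The fallback sets out from 1 and comes back at 5 without passing through any haloalkyne. Addition of one equivalent of Br2 to 1 (CHCl3, rt) should give (E)‑2,3‑dibromoacrylic acid F3 by anti addition. A second, light‑promoted addition (neat Br2, 50 °C) should give 2,2,3,3‑tetrabromopropanoic acid F4. Cold ethanolic KOH should then remove HBr (C3–H and C2–Br) to give 5 after acidification.

Further compounds
F1 | step 6 | [(3,3‑dibromopent‑1‑en‑2‑yl)oxy]trimethylsilane | CCC(Br)(Br)C(=C)O[Si](C)(C)C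
F2 | step 7 | 1,1,2,4,6,6‑hexabromooct‑1‑ene‑3,5‑dione (racemic) | CCC(Br)(Br)C(=O)C(Br)C(=O)C(Br)=C(Br)Br
F3 | step 1 | (E)‑2,3‑dibromoacrylic acid | Br/C=C(/Br)C(=O)O
F4 | step 1 | 2,2,3,3‑tetrabromopropanoic acid | OC(=O)C(Br)(Br)C(Br)Br
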